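**Retrosynthetic overview**

1. Target 11 comes from the protected biflavone 10 by one BCl3 treatment, which removes three MOM ethers and the chelated 5-O-methyl ether. Unit 1 is the 5-hydroxy-7-methoxy-2-(4-methoxyphenyl)chromone half, unit 2 the apigenin half.
2. Key disconnection: in 10 the C3(unit 1)–C6(unit 2) bond and the O1–C2 bond of ring C of unit 1 are cut together. This gives the acyclic o-hydroxyaryl ynone 5 and the 6-iodoapigenin tris-MOM ether 9 (domino 6-endo oxypalladation/reductive elimination).
3. Enabling feature: C3 of unit 1 lies between C2 (bonded to O1 and the anisyl ring) and the C4 carbonyl, so ring C opens at O1–C2 to an ynone whose alkyne carbons are C2 and C3. Closure by O1 on the palladium-bound alkyne leaves palladium on C3, where C6 of ring A of unit 2 is delivered. C6 of unit 2 is the only open position ortho to the chelated 5-OH, so iodine can be placed there selectively.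
4. 5 comes from 2-hydroxy-4,6-dimethoxybenzaldehyde and 4-ethynylanisole (acetylide addition, MnO2). 9 comes from apigenin (7,4'-bis-MOM protection, 5-OH-directed C6 iodination, 5-O-MOM protection).
5. Ring order: rings A, B and C of unit 2 are taken intact from apigenin; rings A and B of unit 1 come from the two aromatic building blocks; ring C of unit 1 is formed last, in the key step.

Key step: step 6

Assumption: the target SMILES carries no stereodescriptor, so the C3–C6 axis between the two units is treated as configurationally undefined (racemate or equilibrating rotamers) and no step has to control it.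

**Route**

Step 1
Reactants: 1 2-hydroxy-4,6-dimethoxybenzaldehyde; 2 4-ethynylanisole
Product: 4 2-[1-hydroxy-3-(4-methoxyphenyl)prop-2-yn-1-yl]-3,5-dimethoxyphenol (racemic), via lithium (4-methoxyphenyl)acetylide 3 (not isolated)
Conditions: 2 (2.6 equiv), n-BuLi (2.5 equiv), THF, −78 °C; then 1, −78 °C to rt; aq NH4Cl
Reagents that add atoms: none
Why: Acetylide 1,2-addition to an aldehyde: the first equivalent of 3 only deprotonates the phenol, the excess adds to the formyl group, and the carbinol centre is formed racemic because nothing biases the two faces (it is removed in step 2).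

Step 2
Reactants: 4 2-[1-hydroxy-3-(4-methoxyphenyl)prop-2-yn-1-yl]-3,5-dimethoxyphenol
Product: 5 1-(2-hydroxy-4,6-dimethoxyphenyl)-3-(4-methoxyphenyl)prop-2-yn-1-one
Conditions: crude 4, activated MnO2 (excess), CH2Cl2, rt; filtration through Celite
Reagents that add atoms: none
Why: MnO2 oxidation of a benzylic, propargylic alcohol is selective and neutral, so the phenol, hydrogen-bonded to the new carbonyl, should neither be oxidised nor add to the ynone.

Step 3
Reactants: 6 apigenin
Product: 7 5-hydroxy-7-(methoxymethoxy)-2-[4-(methoxymethoxy)phenyl]-4H-chromen-4-one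
Conditions: MOMCl (2.3 equiv), iPr2NEt, DMF, 0 °C to rt
Reagents that add atoms: chloromethyl methyl ether (MOMCl), COCCl
Why: O-alkylation of phenols (MOM acetal formation): O7 and O4' are the acidic, unchelated phenols, whereas the 5-OH is held in a hydrogen bond to the C4 carbonyl and should not react with two equivalents of MOMCl and an amine base.

Step 4
Reactants: 7 5-hydroxy-7-(methoxymethoxy)-2-[4-(methoxymethoxy)phenyl]-4H-chromen-4-one
Product: 8 5-hydroxy-6-iodo-7-(methoxymethoxy)-2-[4-(methoxymethoxy)phenyl]-4H-chromen-4-one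
Conditions: BnMe3N+ ICl2− (1.05 equiv), CaCO3, CH2Cl2–MeOH, rt
Reagents that add atoms: benzyltrimethylammonium dichloroiodate, C[N+](C)(C)Cc1ccccc1.Cl[I-]Cl
Why: Electrophilic aromatic iodination: the free 5-OH activates its only open ortho position, C6, more strongly than the 7-OMOM group activates C8, the regiochemistry known for 5-hydroxy-7-alkoxyflavones with this reagent, and CaCO3 takes up the HCl so that the MOM acetals survive.

Step 5
Reactants: 8 5-hydroxy-6-iodo-7-(methoxymethoxy)-2-[4-(methoxymethoxy)phenyl]-4H-chromen-4-one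
Product: 9 6-iodo-5,7-bis(methoxymethoxy)-2-[4-(methoxymethoxy)phenyl]-4H-chromen-4-one
Conditions: NaH (1.3 equiv), DMF, 0 °C; then MOMCl (1.5 equiv), 0 °C to rt
Reagents that add atoms: chloromethyl methyl ether (MOMCl), COCCl
Why: Williamson etherification of the sodium phenoxide: the chelated, hindered 5-OH needs NaH, and masking it removes the ortho-iodophenol that could otherwise enter a Larock heteroannulation with the alkyne or lose iodine in step 6.

Step 6
Reactants: 5 1-(2-hydroxy-4,6-dimethoxyphenyl)-3-(4-methoxyphenyl)prop-2-yn-1-one; 9 6-iodo-5,7-bis(methoxymethoxy)-2-[4-(methoxymethoxy)phenyl]-4H-chromen-4-one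
Product: 10 3-{5,7-bis(methoxymethoxy)-2-[4-(methoxymethoxy)phenyl]-4-oxo-4H-chromen-6-yl}-5,7-dimethoxy-2-(4-methoxyphenyl)-4H-chromen-4-one
Conditions: 9 (1.0 equiv), Pd(PPh3)4 (10 mol %), KOAc (3 equiv), MeCN, 60 °C; 5 (1.3 equiv) added over 6 h by syringe pump
Reagents that add atoms: none
Why: Proposed new method: zerovalent palladium inserts into the C6–I bond of 9, the resulting arylpalladium iodide (divalent palladium) binds the alkyne of 5 as a π-acid, the acetate-assisted phenol oxygen attacks the anisyl-bearing alkyne carbon anti to palladium, and reductive elimination from the C3-bound vinyl(aryl)palladium species forms the C3–C6 bond and returns zerovalent palladium. The closest known reaction type is the Cacchi annulation of o-alkynylphenols with aryl halides to 2,3-disubstituted benzofurans (oxypalladation, then reductive elimination), supported by the electrophile-induced 6-endo closure of o-alkoxyaryl ynones to 3-iodochromones, in which iodine takes the place held here by arylpalladium. Ring C of unit 1 closes in the 6-endo-dig mode through the O1–C2 bond; no stereocentre is formed, and the new C3–C6 axis is not controlled. The step needs 6-endo over 5-exo closure, which the carbonyl-polarised alkyne secures because its anisyl-bearing carbon is the electrophilic end once palladium is bound, and C6 over C8 on unit 2, which the position of the iodine fixes beforehand. It also needs coupling to outrun plain cyclisation of 5 to the 3-unsubstituted flavone, for which the weak base KOAc and the slow addition of 5 to an excess of the arylpalladium species are chosen, while the fully O-protected 9 offers no ortho-hydroxyl for a Larock heteroannulation.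

Step 7
Reactants: 10 3-{5,7-bis(methoxymethoxy)-2-[4-(methoxymethoxy)phenyl]-4-oxo-4H-chromen-6-yl}-5,7-dimethoxy-2-(4-methoxyphenyl)-4H-chromen-4-one
Product: 11 3-[5,7-dihydroxy-2-(4-hydroxyphenyl)-4-oxo-4H-chromen-6-yl]-5-hydroxy-7-methoxy-2-(4-methoxyphenyl)-4H-chromen-4-one (CNP0273448.0)
Conditions: BCl3 (1 M in CH2Cl2, excess), CH2Cl2, −78 °C to rt; then H2O
Reagents that add atoms: none
Why: Lewis-acid ether cleavage: BCl3 opens the three MOM acetals and, through a six-membered chelate with the C4 carbonyl, the peri 5-O-methyl ether of unit 1, whereas the unchelated 7- and 4'-methyl ethers should stay intact under these conditions.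

**Compound list**

1 | 2-hydroxy-4,6-dimethoxybenzaldehyde | COc1cc(O)c(C=O)c(OC)c1 | starting material
2 | 4-ethynylanisole (1-ethynyl-4-methoxybenzene) | COc1ccc(C#C)cc1 | starting material
3 | lithium (4-methoxyphenyl)acetylide | COc1ccc(C#C[Li])cc1 | intermediate
4 | 2-[1-hydroxy-3-(4-methoxyphenyl)prop-2-yn-1-yl]-3,5-dimethoxyphenol (racemic) | COc1ccc(C#CC(O)c2c(O)cc(OC)cc2OC)cc1 | intermediate
5 | 1-(2-hydroxy-4,6-dimethoxyphenyl)-3-(4-methoxyphenyl)prop-2-yn-1-one | COc1ccc(C#CC(=O)c2c(O)cc(OC)cc2OC)cc1 | intermediate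
6 | apigenin (5,7-dihydroxy-2-(4-hydroxyphenyl)-4H-chromen-4-one) | O=c1cc(-c2ccc(O)cc2)oc2cc(O)cc(O)c12 | starting material
7 | 5-hydroxy-7-(methoxymethoxy)-2-[4-(methoxymethoxy)phenyl]-4H-chromen-4-one | COCOc1ccc(cc1)-c1cc(=O)c2c(O)cc(OCOC)cc2o1 | intermediate
8 | 5-hydroxy-6-iodo-7-(methoxymethoxy)-2-[4-(methoxymethoxy)phenyl]-4H-chromen-4-one | COCOc1ccc(cc1)-c1cc(=O)c2c(O)c(I)c(OCOC)cc2o1 | intermediate
9 | 6-iodo-5,7-bis(methoxymethoxy)-2-[4-(methoxymethoxy)phenyl]-4H-chromen-4-one | COCOc1ccc(cc1)-c1cc(=O)c2c(OCOC)c(I)c(OCOC)cc2o1 | intermediate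
10 | 3-{5,7-bis(methoxymethoxy)-2-[4-(methoxymethoxy)phenyl]-4-oxo-4H-chromen-6-yl}-5,7-dimethoxy-2-(4-methoxyphenyl)-4H-chromen-4-one | COc1ccc(cc1)-c1oc2cc(OC)cc(OC)c2c(=O)c1-c1c(OCOC)cc2oc(cc(=O)c2c1OCOC)-c1ccc(OCOC)cc1 | intermediate
11 | 3-[5,7-dihydroxy-2-(4-hydroxyphenyl)-4-oxo-4H-chromen-6-yl]-5-hydroxy-7-methoxy-2-(4-methoxyphenyl)-4H-chromen-4-one (CNP0273448.0) | COc1ccc(-c2oc3cc(OC)cc(O)c3c(=O)c2-c2c(O)cc3oc(-c4ccc(O)cc4)cc(=O)c3c2O)cc1 | target

**Step count**

Total steps: 7. Longest linear sequence: 5 steps (apigenin 6 → 7 → 8 → 9 → 10 → 11, steps 3 to 7). The ynone branch (steps 1 and 2) joins at step 6.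

**Steps most likely to fail**

1. Step 6 (Proposed new method). The ynone may cyclise under base to the 3-unsubstituted flavone or the aurone faster than it is captured by the arylpalladium species. The alkyne may also undergo carbopalladation instead of oxypalladation, or 9 may lose iodine. The fallback uses known chemistry, sets out from 5 and 9 and returns to the route at 10. Electrophilic iodocyclisation of 5 with ICl in CH2Cl2 at −78 °C to 0 °C should give 3-iodo-5,7-dimethoxy-2-(4-methoxyphenyl)-4H-chromen-4-one F1. Palladium-catalysed borylation of 9 with pinacolborane (PdCl2(PPh3)2, Et3N, dioxane, 80 °C) should give 5,7-bis(methoxymethoxy)-2-[4-(methoxymethoxy)phenyl]-6-(4,4,5,5-tetramethyl-1,3,2-dioxaborolan-2-yl)-4H-chromen-4-one F2. Suzuki–Miyaura coupling of F1 with F2 (Pd2(dba)3, SPhos, K3PO4, toluene–H2O, 90 °C) should then give 10.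

2. Step 1. The lithium phenoxide formed first may deactivate the aldehyde so that acetylide addition stalls, and the electron-rich benzylic alcohol of 4 may ionise during work-up. The fallback sets out from 1 and returns at 5. Protection of 1 with MOMCl and iPr2NEt in CH2Cl2 should give 2,4-dimethoxy-6-(methoxymethoxy)benzaldehyde F3. Addition of acetylide 3 (from 2 and n-BuLi, THF, −78 °C) should give 1-[2,4-dimethoxy-6-(methoxymethoxy)phenyl]-3-(4-methoxyphenyl)prop-2-yn-1-ol F4. MnO2 oxidation in CH2Cl2 should give 1-[2,4-dimethoxy-6-(methoxymethoxy)phenyl]-3-(4-methoxyphenyl)prop-2-yn-1-one F5. Brief treatment with HCl in MeOH–THF at rt should remove the carbonyl-flanked MOM group and return 5.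

3. Step 7. Cleavage of the peri methyl ether may stay incomplete, or an unchelated methyl ether may be lost, when all four ethers are removed in one pot. The fallback sets out from 10 and ends at 11, separating the two events. HCl in MeOH–THF at 50 °C should remove only the three MOM groups and give 3-[5,7-dihydroxy-2-(4-hydroxyphenyl)-4-oxo-4H-chromen-6-yl]-5,7-dimethoxy-2-(4-methoxyphenyl)-4H-chromen-4-one F6. AlCl3 in MeCN at 60 °C should then cleave the chelated 5-O-methyl ether alone and give 11.

**Further compounds**

F1 | step 6 | 3-iodo-5,7-dimethoxy-2-(4-methoxyphenyl)-4H-chromen-4-one | COc1ccc(cc1)-c1oc2cc(OC)cc(OC)c2c(=O)c1I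
F2 | step 6 | 5,7-bis(methoxymethoxy)-2-[4-(methoxymethoxy)phenyl]-6-(4,4,5,5-tetramethyl-1,3,2-dioxaborolan-2-yl)-4H-chromen-4-one | COCOc1ccc(cc1)-c1cc(=O)c2c(OCOC)c(B3OC(C)(C)C(C)(C)O3)c(OCOC)cc2o1
F3 | step 1 | 2,4-dimethoxy-6-(methoxymethoxy)benzaldehyde | COCOc1cc(OC)cc(OC)c1C=O
F4 | step 1 | 1-[2,4-dimethoxy-6-(methoxymethoxy)phenyl]-3-(4-methoxyphenyl)prop-2-yn-1-ol (racemic) | COCOc1cc(OC)cc(OC)c1C(O)C#Cc1ccc(OC)cc1
F5 | step 1 | 1-[2,4-dimethoxy-6-(methoxymethoxy)phenyl]-3-(4-methoxyphenyl)prop-2-yn-1-one | COCOc1cc(OC)cc(OC)c1C(=O)C#Cc1ccc(OC)cc1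
F6 | step 7 | 3-[5,7-dihydroxy-2-(4-hydroxyphenyl)-4-oxo-4H-chromen-6-yl]-5,7-dimethoxy-2-(4-methoxyphenyl)-4H-chromen-4-one | COc1ccc(cc1)-c1oc2cc(OC)cc(OC)c2c(=O)c1-c1c(O)cc2oc(cc(=O)c2c1O)-c1ccc(O)cc1
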